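**Retrosynthetic overview**
1. Epimedonin L (11) ⇐ tris-MOM ether 10 by acetal cleavage; no C–C bond is made in the last step.
2. 10 ⇐ 8-iodo-3',5'-dibromoflavone 8 + three equivalents of prenylstannane 9: all three aryl–prenyl bonds are cut at once (threefold Stille coupling, the key step).
3. 8 ⇐ 7 ⇐ 6: the C8–I bond comes from regioselective iodination of the 5,7-dialkoxy ring A; the two ring B bromines are carried from the starting material.
4. 6 ⇐ phloroglucinol 4 + β-ketoester 3 by Mentzer annulation (cuts C4–C4a and O1–C2), so no chalcone is made; 3 ⇐ acetophenone 1 + diethyl carbonate 2.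
5. Ring order: rings A and B are bought as aromatics; ring C (the pyranone) is the only ring formed, in step 2.

Assumption: the target has no stereocentre and no E/Z-isomeric olefin, so every compound below is achiral and the SMILES is the full stereochemical description; partly reacted congeners in the threefold steps 3, 5 and 6 are not counted as separate compounds.

**Route**

Step 1
Reactants: 1 1-(3,5-dibromo-4-hydroxyphenyl)ethanone; 2 diethyl carbonate
Product: 3 ethyl 3-(3,5-dibromo-4-hydroxyphenyl)-3-oxopropanoate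
Conditions: NaH (3.5 equiv), 2 (3 equiv), THF, reflux, 6 h; then 1 M HCl (aq), 0 °C
Reagents that add atoms: none
Why: Crossed Claisen condensation in which excess NaH forms the phenoxide–enolate dianion of 1, this attacks diethyl carbonate, and the stabilised β-ketoester enolate pulls the equilibrium to product while the aryl bromides stay inert (no stereocentre formed).

Step 2
Reactants: 3 ethyl 3-(3,5-dibromo-4-hydroxyphenyl)-3-oxopropanoate; 4 benzene-1,3,5-triol (phloroglucinol)
Product: 6 2-(3,5-dibromo-4-hydroxyphenyl)-5,7-dihydroxy-4H-chromen-4-one, via 1,3-diketone 5 (not isolated)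
Conditions: 3 (2 equiv), anhydrous 4, neat melt, 240 °C, N2 sweep, 1.5 h
Reagents that add atoms: none
Why: Mentzer pyrone synthesis, in which thermal loss of ethanol lets the ester carbon of 3 C-acylate the highly nucleophilic phloroglucinol and the resulting ortho-hydroxyaryl 1,3-diketone cyclodehydrates to ring C, the threefold symmetry of 4 removing any regiochemical question (no stereocentre formed).

Step 3
Reactants: 6 2-(3,5-dibromo-4-hydroxyphenyl)-5,7-dihydroxy-4H-chromen-4-one
Product: 7 2-[3,5-dibromo-4-(methoxymethoxy)phenyl]-5,7-bis(methoxymethoxy)-4H-chromen-4-one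
Conditions: NaH (4 equiv), MOMCl (4 equiv), DMF, 0 °C to rt, 4 h
Reagents that add atoms: chloromethyl methyl ether (MOMCl), COCCl
Why: Williamson-type O-alkylation in which NaH in DMF deprotonates even the chelated 5-OH so that all three phenols are capped, which is required because only a 5-O-alkylated ring A is iodinated at C8 in the next step.

Step 4
Reactants: 7 2-[3,5-dibromo-4-(methoxymethoxy)phenyl]-5,7-bis(methoxymethoxy)-4H-chromen-4-one
Product: 8 2-[3,5-dibromo-4-(methoxymethoxy)phenyl]-8-iodo-5,7-bis(methoxymethoxy)-4H-chromen-4-one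
Conditions: NIS (1.1 equiv), DMF, rt, dark, 12 h
Reagents that add atoms: N-iodosuccinimide (NIS), O=C1CCC(=O)N1I
Why: Electrophilic aromatic iodination that goes to C8 (ortho to O1 and the 7-alkoxy group, para to the 5-alkoxy group) as in 5,7-dialkoxyflavones generally, because C6 is flanked by two MOM ethers and ring B is deactivated by two bromines, while neutral NIS leaves the acetals intact.

Step 5
Reactants: 8 2-[3,5-dibromo-4-(methoxymethoxy)phenyl]-8-iodo-5,7-bis(methoxymethoxy)-4H-chromen-4-one; 9 tributyl(3-methylbut-2-en-1-yl)stannane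
Product: 10 5,7-bis(methoxymethoxy)-2-[4-(methoxymethoxy)-3,5-bis(3-methylbut-2-en-1-yl)phenyl]-8-(3-methylbut-2-en-1-yl)-4H-chromen-4-one
Conditions: 9 (4.5 equiv), Pd(PPh3)4 (10 mol %), degassed DMF, 100 °C, 16 h
Reagents that add atoms: none
Why: Threefold Stille cross-coupling in which zerovalent palladium inserts into the C8–I and both C–Br bonds, the allylic stannane transmetalates rapidly and reductive elimination from the less hindered primary sigma-allyl gives the linear 3-methylbut-2-enyl arene at each site, with the pyranone carbonyl and the acetals untouched (no stereocentre formed).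

Step 6
Reactants: 10 5,7-bis(methoxymethoxy)-2-[4-(methoxymethoxy)-3,5-bis(3-methylbut-2-en-1-yl)phenyl]-8-(3-methylbut-2-en-1-yl)-4H-chromen-4-one
Product: 11 Epimedonin L, 5,7-dihydroxy-2-[4-hydroxy-3,5-bis(3-methylbut-2-en-1-yl)phenyl]-8-(3-methylbut-2-en-1-yl)-4H-chromen-4-one
Conditions: 3 M HCl (aq)/MeOH 1:5, 40 °C, 3 h; then NaHCO3 (aq)
Reagents that add atoms: none
Why: Acid-catalysed acetal exchange of the three MOM ethers with methanol under conditions mild enough, as for other ortho-prenylated phenols, to stay below the threshold for Markovnikov cyclisation of the prenyl groups onto the freed hydroxyls (the target has no stereocentre).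

**Compound list**
1 | 1-(3,5-dibromo-4-hydroxyphenyl)ethanone | CC(=O)c1cc(Br)c(O)c(Br)c1 | starting material
2 | diethyl carbonate | CCOC(=O)OCC | starting material
3 | ethyl 3-(3,5-dibromo-4-hydroxyphenyl)-3-oxopropanoate | CCOC(=O)CC(=O)c1cc(Br)c(O)c(Br)c1 | intermediate
4 | benzene-1,3,5-triol (phloroglucinol) | Oc1cc(O)cc(O)c1 | starting material
5 | 1-(3,5-dibromo-4-hydroxyphenyl)-3-(2,4,6-trihydroxyphenyl)propane-1,3-dione | O=C(CC(=O)c1c(O)cc(O)cc1O)c1cc(Br)c(O)c(Br)c1 | intermediate
6 | 2-(3,5-dibromo-4-hydroxyphenyl)-5,7-dihydroxy-4H-chromen-4-one | O=c1cc(-c2cc(Br)c(O)c(Br)c2)oc2cc(O)cc(O)c12 | intermediate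
7 | 2-[3,5-dibromo-4-(methoxymethoxy)phenyl]-5,7-bis(methoxymethoxy)-4H-chromen-4-one | COCOc1cc(OCOC)c2c(=O)cc(-c3cc(Br)c(OCOC)c(Br)c3)oc2c1 | intermediate
8 | 2-[3,5-dibromo-4-(methoxymethoxy)phenyl]-8-iodo-5,7-bis(methoxymethoxy)-4H-chromen-4-one | COCOc1cc(OCOC)c2c(=O)cc(-c3cc(Br)c(OCOC)c(Br)c3)oc2c1I | intermediate
9 | tributyl(3-methylbut-2-en-1-yl)stannane | CCCC[Sn](CCCC)(CCCC)CC=C(C)C | starting material
10 | 5,7-bis(methoxymethoxy)-2-[4-(methoxymethoxy)-3,5-bis(3-methylbut-2-en-1-yl)phenyl]-8-(3-methylbut-2-en-1-yl)-4H-chromen-4-one | COCOc1cc(OCOC)c2c(=O)cc(-c3cc(CC=C(C)C)c(OCOC)c(CC=C(C)C)c3)oc2c1CC=C(C)C | intermediate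
11 | Epimedonin L, 5,7-dihydroxy-2-[4-hydroxy-3,5-bis(3-methylbut-2-en-1-yl)phenyl]-8-(3-methylbut-2-en-1-yl)-4H-chromen-4-one | CC(C)=CCc1cc(-c2cc(=O)c3c(O)cc(O)c(CC=C(C)C)c3o2)cc(CC=C(C)C)c1O | target

**Totals**
Total step count: 6. Longest linear sequence: 6 steps (1 → 3 → 6 → 7 → 8 → 10 → 11).

**Three steps most likely to fail**

Step 5 (threefold Stille prenylation). The risks are incomplete coupling at one of the three hindered sites, some branched 1,1-dimethylallyl product from coupling at the tertiary allyl terminus, and protodehalogenation. The fallback sets out from 8 and comes back at 10. Threefold Stille allylation of 8 with allyltributylstannane (Pd(PPh3)4, DMF, 100 °C) gives 8-allyl-2-[3,5-diallyl-4-(methoxymethoxy)phenyl]-5,7-bis(methoxymethoxy)-4H-chromen-4-one F1; here both allyl termini give the same product, so there is no regiochemical issue. Threefold olefin cross-metathesis of F1 with 2-methylbut-2-ene (second-generation Grubbs catalyst, CH2Cl2/2-methylbut-2-ene, 40 °C) turns each allyl group into a 3-methylbut-2-enyl group and delivers 10.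

Step 4 (C8 iodination). The risk is C6 iodination or an inseparable C6/C8 mixture. The fallback sets out from 6 and comes back at 11, fixing the C8 substituent by a pericyclic path instead of by electrophilic substitution.
- Selective capping of the two non-chelated phenols of 6 (MOMCl, i-Pr2NEt, CH2Cl2, rt) gives 2-[3,5-dibromo-4-(methoxymethoxy)phenyl]-5-hydroxy-7-(methoxymethoxy)-4H-chromen-4-one F2.
- O-Alkylation of the 5-OH (prenyl bromide, K2CO3, DMF, 60 °C) gives 2-[3,5-dibromo-4-(methoxymethoxy)phenyl]-7-(methoxymethoxy)-5-[(3-methylbut-2-en-1-yl)oxy]-4H-chromen-4-one F3.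
- Para-Claisen–Cope rearrangement catalysed by Eu(fod)3 (10 mol %, CHCl3, 60 °C) moves the prenyl group from O5 through C6 to C8, the only para position. This gives 2-[3,5-dibromo-4-(methoxymethoxy)phenyl]-5-hydroxy-7-(methoxymethoxy)-8-(3-methylbut-2-en-1-yl)-4H-chromen-4-one F4.
- Twofold Stille coupling of F4 with 9 (Pd(PPh3)4, DMF, 100 °C) gives 5-hydroxy-7-(methoxymethoxy)-2-[4-(methoxymethoxy)-3,5-bis(3-methylbut-2-en-1-yl)phenyl]-8-(3-methylbut-2-en-1-yl)-4H-chromen-4-one F5.
- Cleavage of the two MOM ethers of F5 (HCl, MeOH, 40 °C) gives 11.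

Step 6 (MOM removal next to three prenyl groups). The risk is acid-induced chroman formation or hydration of the prenyl olefins. The fallback sets out from 8 and comes back at 11 by reversing the order of events. The MOM ethers of 8 are cleaved first, when no prenyl group is present (HCl, MeOH, 40 °C), to give 2-(3,5-dibromo-4-hydroxyphenyl)-5,7-dihydroxy-8-iodo-4H-chromen-4-one F6. The threefold Stille coupling with 9 (Pd(PPh3)4, DMF, 100 °C) is then run on the unprotected triphenol F6, so 11 is formed directly and never sees acid.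

**Further compounds**
F1 | step 5 | 8-allyl-2-[3,5-diallyl-4-(methoxymethoxy)phenyl]-5,7-bis(methoxymethoxy)-4H-chromen-4-one | COCOc1cc(OCOC)c2c(=O)cc(-c3cc(CC=C)c(OCOC)c(CC=C)c3)oc2c1CC=C
F2 | step 4 | 2-[3,5-dibromo-4-(methoxymethoxy)phenyl]-5-hydroxy-7-(methoxymethoxy)-4H-chromen-4-one | COCOc1cc(O)c2c(=O)cc(-c3cc(Br)c(OCOC)c(Br)c3)oc2c1
F3 | step 4 | 2-[3,5-dibromo-4-(methoxymethoxy)phenyl]-7-(methoxymethoxy)-5-[(3-methylbut-2-en-1-yl)oxy]-4H-chromen-4-one | COCOc1cc(OCC=C(C)C)c2c(=O)cc(-c3cc(Br)c(OCOC)c(Br)c3)oc2c1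
F4 | step 4 | 2-[3,5-dibromo-4-(methoxymethoxy)phenyl]-5-hydroxy-7-(methoxymethoxy)-8-(3-methylbut-2-en-1-yl)-4H-chromen-4-one | COCOc1cc(O)c2c(=O)cc(-c3cc(Br)c(OCOC)c(Br)c3)oc2c1CC=C(C)C
F5 | step 4 | 5-hydroxy-7-(methoxymethoxy)-2-[4-(methoxymethoxy)-3,5-bis(3-methylbut-2-en-1-yl)phenyl]-8-(3-methylbut-2-en-1-yl)-4H-chromen-4-one | COCOc1cc(O)c2c(=O)cc(-c3cc(CC=C(C)C)c(OCOC)c(CC=C(C)C)c3)oc2c1CC=C(C)C
F6 | step 6 | 2-(3,5-dibromo-4-hydroxyphenyl)-5,7-dihydroxy-8-iodo-4H-chromen-4-one | O=c1cc(-c2cc(Br)c(O)c(Br)c2)oc2c(I)c(O)cc(O)c12
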